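**Plan**

- Retrosynthesis: the three silyl ethers come off last, the C3–H bond is traced back to a C3–NO2 bond, and ring C is then cut at O1–C2 and C3–C4 in one operation.
- Enabling feature: C3 of ring C sits between the O1–C2 ether link and the C4 carbinol. A temporary nitro group on C3 makes C2=C3 a Michael acceptor for a ring A phenol and then turns C3 into a nitronate that attacks the ring A formyl carbon (the future C4).
- Forward: ring B is built from 5-bromo-2,4-dihydroxybenzaldehyde into a 1-aryl-1-nitroethene (silylation, methylation, reduction, Stille prenylation, bromide, nitrite displacement, hydroxymethylation, dehydration). Ring C then forms in one step on the symmetric ring A aldehyde.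
- Stereochemistry: C4 is set by a cinchona thiourea catalyst in the nitro-aldol closure. C3 is set when the nitro group is exchanged for hydrogen through a planar C3 radical that takes hydrogen anti to the C4 silyloxy group, giving the 3,4-cis (3R,4R) isoflavan-4-ol.

Key step: step 9

Abbreviations: Ar = 2-methoxy-5-(3-methylbut-2-en-1-yl)-4-[(triisopropylsilyl)oxy]phenyl (ring B); TIPS = triisopropylsilyl; TBS = tert-butyldimethylsilyl.

Remark: which pseudoenantiomer of the cinchona thiourea favours the (4S) carbinol in this closure cannot be predicted with confidence; the one that does, quinine- or quinidine-derived, is identified by a test reaction.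

**Route**

Step 1
Reactants: 1 5-bromo-2,4-dihydroxybenzaldehyde
Product: 2 5-bromo-2-hydroxy-4-[(triisopropylsilyl)oxy]benzaldehyde
Conditions: TIPSCl (1.05 equiv), imidazole, DMF, 0 °C to rt
Reagents that add atoms: triisopropylsilyl chloride, CC(C)[Si](Cl)(C(C)C)C(C)C
Why: Chemoselective O-silylation, in which the 2-hydroxyl is tied up in a hydrogen bond to the formyl group and is the poorer nucleophile, so the bulky silyl chloride should take the free, more acidic 4-hydroxyl.

Step 2
Reactants: 2 5-bromo-2-hydroxy-4-[(triisopropylsilyl)oxy]benzaldehyde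
Product: 3 5-bromo-2-methoxy-4-[(triisopropylsilyl)oxy]benzaldehyde
Conditions: MeOH, PPh3, DIAD, THF, 0 °C to rt
Reagents that add atoms: methanol, CO
Why: Mitsunobu etherification with methanol alkylates the remaining acidic phenol under neutral conditions, which avoids carbonate bases that could loosen an aryl silyl ether para to a formyl group.

Step 3
Reactants: 3 5-bromo-2-methoxy-4-[(triisopropylsilyl)oxy]benzaldehyde
Product: 4 {5-bromo-2-methoxy-4-[(triisopropylsilyl)oxy]phenyl}methanol
Conditions: NaBH4, THF/EtOH, 0 °C
Reagents that add atoms: none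
Why: Borohydride reduction of an aromatic aldehyde to the benzylic alcohol, placed here so that no electrophilic carbonyl group is present when the allylstannane is introduced.

Step 4
Reactants: 4 {5-bromo-2-methoxy-4-[(triisopropylsilyl)oxy]phenyl}methanol; 5 tributyl(3-methylbut-2-en-1-yl)stannane
Product: 6 {2-methoxy-5-(3-methylbut-2-en-1-yl)-4-[(triisopropylsilyl)oxy]phenyl}methanol (ArCH2OH)
Conditions: Pd(PPh3)4 (5 mol%), DMF, 95 °C
Reagents that add atoms: none
Why: Stille coupling, in which zerovalent palladium inserts into the aryl bromide, the allyl group is transferred from tin and reductive elimination at the unsubstituted allyl terminus should give the linear prenyl arene, while the neutral conditions spare the silyl ether and the free alcohol.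

Step 5
Reactants: 6 {2-methoxy-5-(3-methylbut-2-en-1-yl)-4-[(triisopropylsilyl)oxy]phenyl}methanol
Product: 7 [4-(bromomethyl)-5-methoxy-2-(3-methylbut-2-en-1-yl)phenoxy]triisopropylsilane (ArCH2Br)
Conditions: CBr4, PPh3, CH2Cl2, 0 °C
Reagents that add atoms: carbon tetrabromide, BrC(Br)(Br)Br
Why: Appel reaction, which converts the primary benzylic alcohol into the bromide under neutral conditions that leave the prenyl alkene and the aryl silyl ether untouched, the electron-rich bromide being carried on at once without storage.

Step 6
Reactants: 7 [4-(bromomethyl)-5-methoxy-2-(3-methylbut-2-en-1-yl)phenoxy]triisopropylsilane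
Product: 8 [5-methoxy-2-(3-methylbut-2-en-1-yl)-4-(nitromethyl)phenoxy]triisopropylsilane (ArCH2NO2)
Conditions: NaNO2, urea, DMF, −20 °C
Reagents that add atoms: sodium nitrite, [Na+].[O-]N=O
Why: Kornblum nitrite displacement (the polar-solvent form of the Victor Meyer reaction), in which nitrite attacks the primary benzylic bromide in an SN2 manner mainly through nitrogen, the low temperature being chosen to hold back ionisation of the electron-rich benzylic system that would favour the nitrite ester.

Step 7
Reactants: 8 [5-methoxy-2-(3-methylbut-2-en-1-yl)-4-(nitromethyl)phenoxy]triisopropylsilane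
Product: 9 2-Ar-2-nitroethan-1-ol (racemic)
Conditions: paraformaldehyde (1.0 equiv), Et3N (0.2 equiv), THF, 0 °C to rt
Reagents that add atoms: formaldehyde (from paraformaldehyde), C=O
Why: Henry (nitro-aldol) addition of the acidic arylnitromethane to formaldehyde under catalytic amine base, where one equivalent of formaldehyde and the hindrance of the ortho-methoxyaryl group should stop the reaction at the mono-adduct, whose new stereocentre is racemic and is destroyed in the next step.

Step 8
Reactants: 9 2-Ar-2-nitroethan-1-ol
Product: 11 1-Ar-1-nitroethene, via mesylate 10 (not isolated)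
Conditions: MsCl, i-Pr2NEt, CH2Cl2, −78 to −20 °C
Reagents that add atoms: none
Why: Dehydration by sulfonylation and E1cB elimination, in which the primary alcohol is mesylated and the amine removes the acidic proton next to the nitro group to expel mesylate, giving the 1,1-disubstituted nitroalkene that is kept cold and used directly because such nitroalkenes polymerise.

Step 9
Reactants: 11 1-Ar-1-nitroethene; 12 2,6-dihydroxy-4-methoxybenzaldehyde (1.2 equiv)
Product: 14 (3R,4S)-3-Ar-7-methoxy-3-nitrochromane-4,5-diol, via oxa-Michael adduct 13 (not isolated)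
Conditions: 1-[3,5-bis(trifluoromethyl)phenyl]-3-(6'-methoxycinchonan-9-yl)thiourea (10 mol%, 9-epi-quinine or 9-epi-quinidine pseudoenantiomer as required to give 14), toluene/CH2Cl2, −20 °C, slow addition of 11
Reagents that add atoms: none
Why: The quinuclidine nitrogen of the bifunctional catalyst deprotonates one of the two equivalent phenols of 12 while the thiourea binds the nitro group of 11, so the phenoxide adds to the unsubstituted alkene terminus (O1–C2, intermolecular oxa-Michael addition), and the nitronate 13, still held beside the ammonium-activated formyl group, closes ring C by a 6-exo-trig nitro-aldol (Henry) addition that forms C3–C4. The closest known reaction type is the amine–thiourea-catalysed oxa-Michael–Henry domino reaction of salicylaldehydes with nitroalkenes, applied here to a 1,1-disubstituted nitroalkene so that stereochemistry arises only in the Henry step. The C4 carbinol centre is set by the catalyst, which should present one face of the formyl group to the bound nitronate, and the quaternary C3 centre follows from the closed, hydrogen-bonded transition state that places nitro and hydroxyl cis; C3 is erased later, so only C4 has to be controlled. The step needs O- over C-alkylation of the electron-rich phenol and a single addition: the formyl group lowers the nucleophilicity of the ring carbons, only the O-adduct can be drained by ring closure, and the symmetry of 12 means either phenol leads to the same product with the spare one becoming the C5 hydroxyl. Because C3 carries no hydrogen the adduct cannot lose water to a nitrochromene, and the low temperature is meant to limit retro-Henry equilibration before the carbinol is silylated.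

Step 10
Reactants: 14 (3R,4S)-3-Ar-7-methoxy-3-nitrochromane-4,5-diol
Product: 15 (3R,4S)-3-Ar-4,5-bis[(tert-butyldimethylsilyl)oxy]-7-methoxy-3-nitrochromane
Conditions: TBSOTf (3 equiv), 2,6-lutidine, CH2Cl2, −78 to 0 °C
Reagents that add atoms: tert-butyldimethylsilyl trifluoromethanesulfonate, CC(C)(C)[Si](C)(C)OS(=O)(=O)C(F)(F)F
Why: O-silylation with a silyl triflate and a hindered pyridine base is fast at low temperature and barely basic, so the phenol and the hindered secondary carbinol should both be capped without retro-Henry opening of the beta-nitro alcohol.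

Step 11
Reactants: 15 (3R,4S)-3-Ar-4,5-bis[(tert-butyldimethylsilyl)oxy]-7-methoxy-3-nitrochromane
Product: 16 (3R,4R)-3-Ar-4,5-bis[(tert-butyldimethylsilyl)oxy]-7-methoxychromane
Conditions: Bu3SnH, AIBN, toluene, 80 °C
Reagents that add atoms: none
Why: Tin hydride radical denitration of a tertiary benzylic nitro compound, in which stannyl radical addition to the nitro group and C–N fragmentation give a planar benzylic C3 radical and, because peri strain with the C5 silyloxy group holds the C4 silyloxy group pseudoaxial, hydrogen should be delivered from Bu3SnH to the opposite face, placing the aryl group cis to O4 and setting (3R).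

Step 12
Reactants: 16 (3R,4R)-3-Ar-4,5-bis[(tert-butyldimethylsilyl)oxy]-7-methoxychromane
Product: 17 (3R,4R)-3-[4-hydroxy-2-methoxy-5-(3-methylbut-2-en-1-yl)phenyl]-7-methoxychromane-4,5-diol
Conditions: TBAF, AcOH, THF, 0 °C to rt
Reagents that add atoms: none
Why: Fluoride-mediated desilylation cleaves the two aryl silyl ethers and the secondary silyl ether, buffered with acetic acid so that the electron-rich benzylic carbinol meets neither strong base nor acid and no stereocentre is touched.

**Compound list**

1 | 5-bromo-2,4-dihydroxybenzaldehyde | O=Cc1cc(Br)c(O)cc1O | starting material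
2 | 5-bromo-2-hydroxy-4-[(triisopropylsilyl)oxy]benzaldehyde | O=Cc1cc(Br)c(O[Si](C(C)C)(C(C)C)C(C)C)cc1O | intermediate
3 | 5-bromo-2-methoxy-4-[(triisopropylsilyl)oxy]benzaldehyde | O=Cc1cc(Br)c(O[Si](C(C)C)(C(C)C)C(C)C)cc1OC | intermediate
4 | {5-bromo-2-methoxy-4-[(triisopropylsilyl)oxy]phenyl}methanol | OCc1cc(Br)c(O[Si](C(C)C)(C(C)C)C(C)C)cc1OC | intermediate
5 | tributyl(3-methylbut-2-en-1-yl)stannane | CCCC[Sn](CCCC)(CCCC)CC=C(C)C | starting material
6 | {2-methoxy-5-(3-methylbut-2-en-1-yl)-4-[(triisopropylsilyl)oxy]phenyl}methanol | OCc1cc(CC=C(C)C)c(O[Si](C(C)C)(C(C)C)C(C)C)cc1OC | intermediate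
7 | [4-(bromomethyl)-5-methoxy-2-(3-methylbut-2-en-1-yl)phenoxy]triisopropylsilane | BrCc1cc(CC=C(C)C)c(O[Si](C(C)C)(C(C)C)C(C)C)cc1OC | intermediate
8 | [5-methoxy-2-(3-methylbut-2-en-1-yl)-4-(nitromethyl)phenoxy]triisopropylsilane | [O-][N+](=O)Cc1cc(CC=C(C)C)c(O[Si](C(C)C)(C(C)C)C(C)C)cc1OC | intermediate
9 | 2-{2-methoxy-5-(3-methylbut-2-en-1-yl)-4-[(triisopropylsilyl)oxy]phenyl}-2-nitroethan-1-ol (racemic) | OCC(c1cc(CC=C(C)C)c(O[Si](C(C)C)(C(C)C)C(C)C)cc1OC)[N+](=O)[O-] | intermediate
10 | methanesulfonate of 9 (formed in the flask, not isolated) | CS(=O)(=O)OCC(c1cc(CC=C(C)C)c(O[Si](C(C)C)(C(C)C)C(C)C)cc1OC)[N+](=O)[O-] | intermediate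
11 | [5-methoxy-2-(3-methylbut-2-en-1-yl)-4-(1-nitroethenyl)phenoxy]triisopropylsilane (1-Ar-1-nitroethene) | C=C(c1cc(CC=C(C)C)c(O[Si](C(C)C)(C(C)C)C(C)C)cc1OC)[N+](=O)[O-] | intermediate
12 | 2,6-dihydroxy-4-methoxybenzaldehyde | COc1cc(O)c(C=O)c(O)c1 | starting material
13 | 2-(2-Ar-2-nitroethoxy)-6-hydroxy-4-methoxybenzaldehyde, present as its catalyst-bound nitronate (not isolated) | COc1cc(O)c(C=O)c(OCC(c2cc(CC=C(C)C)c(O[Si](C(C)C)(C(C)C)C(C)C)cc2OC)[N+](=O)[O-])c1 | intermediate
14 | (3R,4S)-3-Ar-7-methoxy-3-nitrochromane-4,5-diol | COc1cc(O)c2c(c1)OC[C@]([N+](=O)[O-])(c1cc(CC=C(C)C)c(O[Si](C(C)C)(C(C)C)C(C)C)cc1OC)[C@H]2O | intermediate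
15 | (3R,4S)-3-Ar-4,5-bis[(tert-butyldimethylsilyl)oxy]-7-methoxy-3-nitrochromane | COc1cc(O[Si](C)(C)C(C)(C)C)c2c(c1)OC[C@]([N+](=O)[O-])(c1cc(CC=C(C)C)c(O[Si](C(C)C)(C(C)C)C(C)C)cc1OC)[C@H]2O[Si](C)(C)C(C)(C)C | intermediate
16 | (3R,4R)-3-Ar-4,5-bis[(tert-butyldimethylsilyl)oxy]-7-methoxychromane | COc1cc(O[Si](C)(C)C(C)(C)C)c2c(c1)OC[C@@H](c1cc(CC=C(C)C)c(O[Si](C(C)C)(C(C)C)C(C)C)cc1OC)[C@H]2O[Si](C)(C)C(C)(C)C | intermediate
17 | (3R,4R)-3-[4-hydroxy-2-methoxy-5-(3-methylbut-2-en-1-yl)phenyl]-7-methoxychromane-4,5-diol | COc1cc(O)c2c(c1)OC[C@@H](c1cc(CC=C(C)C)c(O)cc1OC)[C@H]2O | target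

**Step count**

Total: 12 steps. Longest linear sequence: 12 steps (1 to 17); compounds 5 and 12 are bought and enter at steps 4 and 9.

**Steps most likely to fail**

1. Step 9. The nitro-aldol closure onto the electron-rich, hydrogen-bonded aldehyde may be reversible under the amine catalyst, which would wash out the catalyst-set C4 configuration; anionic oligomerisation of the nitroalkene may also compete with conjugate addition. The fallback sets out from 11 and 12 and returns to the route at 17; it keeps the nitro-based ring construction and moves all stereocontrol to a ketone reduction.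
   - Stirring 11 and 12 with DABCO in THF should give the annulation product without enantiocontrol, racemic 3-Ar-7-methoxy-3-nitrochromane-4,5-diol F1.
   - Bu3SnH/AIBN in toluene at 80 °C removes the nitro group to give 3-Ar-7-methoxychromane-4,5-diol F2 as a stereoisomer mixture.
   - MnO2 in CH2Cl2 oxidises the benzylic carbinol to the racemic isoflavanone 3-Ar-5-hydroxy-7-methoxychroman-4-one F3.
   - Noyori asymmetric transfer hydrogenation with RuCl[(R,R)-TsDPEN](p-cymene) in HCO2H/Et3N, under which the C3 centre next to the ketone epimerises (dynamic kinetic resolution), should give the cis alcohol (3R,4R)-3-Ar-7-methoxychromane-4,5-diol F4.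
   - TBAF/AcOH then gives 17.

2. Step 11. Hydrogen transfer to the planar C3 radical may proceed with poor facial discrimination, giving both C3 epimers. The fallback sets out from 14 and returns at 17. Dess–Martin periodinane in CH2Cl2 oxidises the carbinol to (3R)-3-Ar-5-hydroxy-7-methoxy-3-nitrochroman-4-one F5. Bu3SnH/AIBN denitrates this alpha-nitro ketone to the isoflavanone F3, and the transfer hydrogenation and desilylation described under step 9 carry the isoflavanone F3 through the cis alcohol F4 to 17. The cis relationship then rests on the ketone reduction and not on the radical.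

3. Step 6. The electron-rich benzylic bromide may ionise, so that nitrite reacts through oxygen or the bromide alkylates itself instead of undergoing clean SN2 attack by nitrogen. The fallback sets out from 3, bypasses steps 3 to 6 and returns at 8; the C–N bond is never made by substitution.
   - NH2OH·HCl/NaOAc in EtOH converts the aldehyde into 5-bromo-2-methoxy-4-[(triisopropylsilyl)oxy]benzaldehyde oxime F6.
   - NaBO3·4H2O in AcOH at 55 °C oxidises the oxime nitrogen, at a stage where no alkene is present, to give [2-bromo-5-methoxy-4-(nitromethyl)phenoxy]triisopropylsilane F7.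
   - Stille coupling of F7 with 5 (Pd(PPh3)4, DMF, 95 °C) installs the prenyl group and gives 8.

**Further compounds**

F1 | step 9 | racemic 3-Ar-7-methoxy-3-nitrochromane-4,5-diol (diastereomer mixture) | COc1cc(O)c2c(c1)OCC([N+](=O)[O-])(c1cc(CC=C(C)C)c(O[Si](C(C)C)(C(C)C)C(C)C)cc1OC)C2O
F2 | step 9 | 3-Ar-7-methoxychromane-4,5-diol (stereoisomer mixture) | COc1cc(O)c2c(c1)OCC(c1cc(CC=C(C)C)c(O[Si](C(C)C)(C(C)C)C(C)C)cc1OC)C2O
F3 | step 9 | racemic 3-Ar-5-hydroxy-7-methoxychroman-4-one | COc1cc(O)c2c(c1)OCC(c1cc(CC=C(C)C)c(O[Si](C(C)C)(C(C)C)C(C)C)cc1OC)C2=O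
F4 | step 9 | (3R,4R)-3-Ar-7-methoxychromane-4,5-diol | COc1cc(O)c2c(c1)OC[C@@H](c1cc(CC=C(C)C)c(O[Si](C(C)C)(C(C)C)C(C)C)cc1OC)[C@H]2O
F5 | step 11 | (3R)-3-Ar-5-hydroxy-7-methoxy-3-nitrochroman-4-one | COc1cc(O)c2c(c1)OC[C@]([N+](=O)[O-])(c1cc(CC=C(C)C)c(O[Si](C(C)C)(C(C)C)C(C)C)cc1OC)C2=O
F6 | step 6 | 5-bromo-2-methoxy-4-[(triisopropylsilyl)oxy]benzaldehyde oxime | ON=Cc1cc(Br)c(O[Si](C(C)C)(C(C)C)C(C)C)cc1OC
F7 | step 6 | [2-bromo-5-methoxy-4-(nitromethyl)phenoxy]triisopropylsilane | [O-][N+](=O)Cc1cc(Br)c(O[Si](C(C)C)(C(C)C)C(C)C)cc1OC
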